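Ring A is cut first, at C8–C8a and C5–C4a. This leaves a C4a-sulfinyl (2S)-2-aryl-2,3-dihydropyran-4-one and a 1-methoxy-1,3-bis(silyloxy)diene that already carries the C8 prenyl group. Ring C is then cut at C2–C3 and O1–C8a.
Enabling feature: ring C without ring A (O1, C2, C3, C4, C4a, C8a) is a cyclic vinylogous ester. Its C3–C4–C4a–C8a chain has the oxygen pattern of 1-methoxy-3-(trimethylsilyloxy)buta-1,3-diene, and C2–O1 is the former carbonyl group of the ring-B aldehyde.
Forward order: ring B is bought and receives its C2' prenyl and C1' formyl groups. Ring C is closed by an asymmetric hetero-Diels–Alder reaction, ring A is annulated last by a Diels–Alder reaction and aromatised, and the MOM group is removed at the end.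
The C8/C6 prenyl question is settled by polarity: C8a, the oxygen-bearing β-carbon of the enone, is the only site open to the nucleophilic, prenylated diene terminus.
Stereochemistry: C2 is the only stereocentre. It is set by (S)-BINOL on titanium during ring-C closure, and no later step uses a base able to deprotonate C3.

Key step: step 4

Assumption: the facial sense of the Ti(OiPr)4/(S)-BINOL catalyst is taken to be the one it shows when allyl and silyl enol ether nucleophiles add to aromatic aldehydes (Si-face attack, (S)-carbinol). If aldehyde 8 responded in the opposite sense, (R)-BINOL would be used with nothing else changed.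
Notation: flavanone numbering (O1, C2, C3, C4, C4a, C5–C8, C8a, primed positions for ring B) is used for all intermediates. Ar = 3-methoxy-4-(methoxymethoxy)-2-(3-methylbut-2-enyl)phenyl; prenyl = 3-methylbut-2-enyl.

Step 1
Reactants: 1 4-bromo-2-methoxyphenol
Product: 2 4-bromo-2-methoxy-1-(methoxymethoxy)benzene
Conditions: MOMCl, iPr2NEt, CH2Cl2, 0 °C to rt
Reagents that add atoms: chloromethyl methyl ether (MOMCl), COCCl
Why: Williamson-type O-alkylation of the phenol gives an acetal that tolerates lithium amides, alkyllithiums and the mild Lewis acid of step 4 and can be removed with dilute acid at the end.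

Step 2
Reactants: 2 4-bromo-2-methoxy-1-(methoxymethoxy)benzene; 3 prenyl bromide (1-bromo-3-methylbut-2-ene)
Product: 6 1-bromo-3-methoxy-4-(methoxymethoxy)-2-(3-methylbut-2-enyl)benzene, via 3-lithioarene 4 (not isolated), via arylcopper 5 (not isolated)
Conditions: LiN(iPr)2, THF, −78 °C; CuBr·SMe2, −78 °C; 3, −78 to 0 °C
Reagents that add atoms: none
Why: Directed ortho-lithiation removes the most acidic ring proton, the one flanked by Br and OMe, transmetalation to monovalent copper at −78 °C forestalls loss of LiBr to an aryne, and allylic substitution of 3 occurs at its unhindered CH2 terminus (SN2 mode) because the γ-carbon is fully substituted.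

Step 3
Reactants: 6 1-bromo-3-methoxy-4-(methoxymethoxy)-2-(3-methylbut-2-enyl)benzene
Product: 8 3-methoxy-4-(methoxymethoxy)-2-(3-methylbut-2-enyl)benzaldehyde, via aryllithium 7 (not isolated)
Conditions: n-BuLi, THF, −78 °C; DMF, −78 to 0 °C; H2O
Reagents that add atoms: N,N-dimethylformamide, CN(C)C=O
Why: Bromine–lithium exchange is faster at −78 °C than deprotonation of the benzylic-allylic CH2, and formylation of 7 with DMF (Bouveault aldehyde synthesis) places the future C2 carbon at C1'.

Step 4
Reactants: 8 3-methoxy-4-(methoxymethoxy)-2-(3-methylbut-2-enyl)benzaldehyde; 9 (E)-1-methoxy-3-(trimethylsilyloxy)buta-1,3-diene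
Product: 11 (2S)-2-Ar-2,3-dihydro-4H-pyran-4-one, via silylated aldol adduct 10 (not isolated)
Conditions: (S)-BINOL (20 mol %), Ti(OiPr)4 (10 mol %), 4 Å MS, Et2O, −20 °C; then CF3CO2H (0.2 equiv), CH2Cl2, 0 °C; aq. NaHCO3
Reagents that add atoms: none
Why: The complex of tetravalent titanium formed from Ti(OiPr)4 and (S)-BINOL binds the formyl oxygen of 8, and the CH2 terminus of 9 adds to the carbonyl carbon (C2–C3) in a Mukaiyama aldol event with silyl transfer to give 10. Ring C is then closed under CF3CO2H by 6-endo-trig oxa-Michael attack of the C2 oxygen on the methoxy-bearing carbon (O1–C8a) followed by loss of methanol, so that the two operations add up to a formal [4+2] cycloaddition of the C=O group across the diene. The closest known reaction type is the titanium–BINOL-catalysed enantioselective hetero-Diels–Alder reaction of aromatic aldehydes with 1-alkoxy-3-silyloxydienes to 2-aryl-2,3-dihydropyran-4-ones. C2 is the only new stereocentre and is controlled by the ligand alone: the (S)-binaphthoxide shields the Re face of the bound aldehyde, Si-face attack gives (2S), and the cyclisation does not touch the C2–O bond. The step needs face selectivity, which the catalyst supplies, and regioselectivity, which the substrates secure themselves because the silyl enol ether terminus is the only nucleophilic carbon of 9 that can reach the only electrophilic carbon of 8. The prenyl alkene and the MOM acetal are spectators towards the mild Lewis acid and meet the Brønsted acid only briefly at 0 °C.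

Step 5
Reactants: 11 (2S)-2-Ar-2,3-dihydro-4H-pyran-4-one
Product: 12 (2S)-2-Ar-5-iodo-2,3-dihydro-4H-pyran-4-one (iodine on C4a)
Conditions: I2, pyridine, CH2Cl2, 0 °C to rt, dark
Reagents that add atoms: iodine, II
Why: α-Iodination of an enone with I2/pyridine succeeds because C4a is the nucleophilic carbon of the vinylogous ester and pyridine takes up the proton, while the prenyl alkene only complexes iodine reversibly in the absence of a trapping nucleophile and the weak base leaves C3–H and hence C2 untouched.

Step 6
Reactants: 12 (2S)-2-Ar-5-iodo-2,3-dihydro-4H-pyran-4-one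
Product: 13 (2S)-2-Ar-5-(phenylthio)-2,3-dihydro-4H-pyran-4-one
Conditions: Bu3SnSPh, Pd(PPh3)4 (5 mol %), toluene, 80 °C
Reagents that add atoms: tributyl(phenylthio)stannane, CCCC[Sn](CCCC)(CCCC)Sc1ccccc1
Why: Palladium-catalysed C–S cross-coupling of an alkenyl iodide with a tin thiolate (oxidative addition to zerovalent palladium, Stille-type transmetalation, reductive elimination) runs without added base, so neither thiolate conjugate addition at C8a nor retro-oxa-Michael opening of C2–O1 is provoked.

Step 7
Reactants: 13 (2S)-2-Ar-5-(phenylthio)-2,3-dihydro-4H-pyran-4-one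
Product: 14 (2S)-2-Ar-5-(phenylsulfinyl)-2,3-dihydro-4H-pyran-4-one (both epimers at sulfur)
Conditions: 30% aq. H2O2 (1.1 equiv), (CF3)2CHOH, 0 °C to rt
Reagents that add atoms: hydrogen peroxide, OO
Why: In this chemoselective sulfide-to-sulfoxide oxidation the fluorinated alcohol activates H2O2 towards sulfur by hydrogen bonding and deactivates the sulfoxide formed, so sulfone formation and epoxidation of the prenyl alkene are not expected, and the new sulfur stereocentre is left uncontrolled because it is expelled in step 11.

Step 8
Reactants: 15 methyl acetoacetate; 3 prenyl bromide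
Product: 17 methyl 7-methyl-3-oxooct-6-enoate, via sodium lithium dianion 16 (not isolated)
Conditions: NaH, THF, 0 °C; n-BuLi, 0 °C; 3, 0 °C to rt; 1 M aq. HCl
Reagents that add atoms: none
Why: In the γ-alkylation of a β-keto ester dianion the terminal carbanion, generated last, is the more nucleophilic site and displaces bromide from 3 in an SN2 reaction.

Step 9
Reactants: 17 methyl 7-methyl-3-oxooct-6-enoate
Product: 18 methyl 7-methyl-3-(trimethylsilyloxy)octa-2,6-dienoate (geometry at C2=C3 of no consequence)
Conditions: Me3SiCl, Et3N, toluene, rt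
Reagents that add atoms: chlorotrimethylsilane, C[Si](C)(C)Cl
Why: Silyl enol ether formation from the enolised β-keto ester masks the acidic C2 position so that the next base acts at C4.

Step 10
Reactants: 18 methyl 7-methyl-3-(trimethylsilyloxy)octa-2,6-dienoate
Product: 20 (3Z)-1-methoxy-7-methyl-1,3-bis(trimethylsilyloxy)octa-1,3,6-triene, via lithium dienolate 19 (not isolated)
Conditions: LiN(iPr)2, THF, −78 °C; Me3SiCl, −78 °C to rt
Reagents that add atoms: chlorotrimethylsilane, C[Si](C)(C)Cl
Why: Kinetic γ-deprotonation of the 3-silyloxy enoate and O-silylation of the dienolate is the standard second stage of 1,3-bis(silyloxy)diene synthesis and should place the alkyl chain cis to the C3 silyloxy group, that is, outward in the s-cis diene.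

Step 11
Reactants: 14 (2S)-2-Ar-5-(phenylsulfinyl)-2,3-dihydro-4H-pyran-4-one; 20 (3Z)-1-methoxy-7-methyl-1,3-bis(trimethylsilyloxy)octa-1,3,6-triene
Product: 23 (2S)-2-Ar-5,7-dihydroxy-8-prenylchroman-4-one, via cycloadduct 21 (not isolated), via cyclohexadiene ketal 22 (not isolated)
Conditions: 20 (2.5 equiv), toluene, 90 °C, sealed tube; then 0.5 M aq. HCl, THF, 0 °C
Reagents that add atoms: none
Why: Proposed new method: the sulfinyl group and the C4 carbonyl group, both on C4a, lower the LUMO of the C4a=C8a bond and polarise it so that the nucleophilic, prenyl-bearing diene terminus bonds to C8a (C8–C8a) and the ketene acetal carbon to C4a (C5–C4a) in an asynchronous Diels–Alder reaction, the C8a–H of 21, which is cis to sulfur, then allows thermal syn-elimination of benzenesulfenic acid under neutral conditions to give 22, and dilute acid collapses the C5 mixed ketal with loss of methanol and both silyl groups to the phloroglucinol ring; the closest known reaction types are the tandem Diels–Alder/sulfoxide elimination of 2-sulfinyl enones and sulfinylquinones and the resorcinol-forming cycloaddition of 1-methoxy-1,3-bis(silyloxy)dienes with haloquinones and alkynes, neither of which has been shown on a β-alkoxy enone such as a dihydropyranone.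

Step 12
Reactants: 23 (2S)-2-Ar-5,7-dihydroxy-8-prenylchroman-4-one
Product: 24 (2S)-5,7-dihydroxy-2-[4-hydroxy-3-methoxy-2-(3-methylbut-2-enyl)phenyl]-8-(3-methylbut-2-enyl)chroman-4-one (CNP0282226.1)
Conditions: 3 M aq. HCl, MeOH, 40 °C
Reagents that add atoms: none
Why: Acid-catalysed acetal hydrolysis removes the aryl MOM ether under conditions routinely tolerated by prenylated polyphenols, and acid is chosen over base because C2 epimerises mainly through base-induced ring opening to the chalcone.

Compound list
1 | 4-bromo-2-methoxyphenol | COc1cc(Br)ccc1O | starting material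
2 | 4-bromo-2-methoxy-1-(methoxymethoxy)benzene | COCOc1ccc(Br)cc1OC | intermediate
3 | prenyl bromide (1-bromo-3-methylbut-2-ene) | CC(C)=CCBr | starting material
4 | [6-bromo-2-methoxy-3-(methoxymethoxy)phenyl]lithium (not isolated) | COCOc1ccc(Br)c([Li])c1OC | intermediate
5 | [6-bromo-2-methoxy-3-(methoxymethoxy)phenyl]copper (not isolated) | COCOc1ccc(Br)c([Cu])c1OC | intermediate
6 | 1-bromo-3-methoxy-4-(methoxymethoxy)-2-(3-methylbut-2-enyl)benzene | COCOc1ccc(Br)c(CC=C(C)C)c1OC | intermediate
7 | [3-methoxy-4-(methoxymethoxy)-2-(3-methylbut-2-enyl)phenyl]lithium (not isolated) | COCOc1ccc([Li])c(CC=C(C)C)c1OC | intermediate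
8 | 3-methoxy-4-(methoxymethoxy)-2-(3-methylbut-2-enyl)benzaldehyde | COc1c(OCOC)ccc(C=O)c1CC=C(C)C | intermediate
9 | (E)-1-methoxy-3-(trimethylsilyloxy)buta-1,3-diene | CO/C=C/C(=C)O[Si](C)(C)C | starting material
10 | (1E,5S)-5-Ar-1-methoxy-5-(trimethylsilyloxy)pent-1-en-3-one (not isolated) | CO/C=C/C(=O)C[C@H](O[Si](C)(C)C)c1ccc(OCOC)c(OC)c1CC=C(C)C | intermediate
11 | (2S)-2-[3-methoxy-4-(methoxymethoxy)-2-(3-methylbut-2-enyl)phenyl]-2,3-dihydro-4H-pyran-4-one | COc1c(OCOC)ccc([C@@H]2CC(=O)C=CO2)c1CC=C(C)C | intermediate
12 | (2S)-2-Ar-5-iodo-2,3-dihydro-4H-pyran-4-one | COc1c(OCOC)ccc([C@@H]2CC(=O)C(I)=CO2)c1CC=C(C)C | intermediate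
13 | (2S)-2-Ar-5-(phenylthio)-2,3-dihydro-4H-pyran-4-one | COc1c(OCOC)ccc([C@@H]2CC(=O)C(Sc3ccccc3)=CO2)c1CC=C(C)C | intermediate
14 | (2S)-2-Ar-5-(phenylsulfinyl)-2,3-dihydro-4H-pyran-4-one, both epimers at sulfur | COc1c(OCOC)ccc([C@@H]2CC(=O)C(S(=O)c3ccccc3)=CO2)c1CC=C(C)C | intermediate
15 | methyl acetoacetate | COC(=O)CC(C)=O | starting material
16 | sodium lithium 1-methoxybuta-1,3-diene-1,3-diolate, the dianion of 15 (not isolated) | [Na+].[Li+].COC([O-])=CC([O-])=C | intermediate
17 | methyl 7-methyl-3-oxooct-6-enoate | COC(=O)CC(=O)CCC=C(C)C | intermediate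
18 | methyl 7-methyl-3-(trimethylsilyloxy)octa-2,6-dienoate, C2=C3 geometry undefined | COC(=O)C=C(CCC=C(C)C)O[Si](C)(C)C | intermediate
19 | lithium (3Z)-1-methoxy-7-methyl-3-(trimethylsilyloxy)octa-1,3,6-trien-1-olate (not isolated) | [Li]OC(OC)=C/C(O[Si](C)(C)C)=C/CC=C(C)C | intermediate
20 | (3Z)-1-methoxy-7-methyl-1,3-bis(trimethylsilyloxy)octa-1,3,6-triene, ketene acetal geometry undefined | COC(O[Si](C)(C)C)=C/C(O[Si](C)(C)C)=C/CC=C(C)C | intermediate
21 | (2S)-2-Ar-5-methoxy-4a-(phenylsulfinyl)-8-prenyl-5,7-bis(trimethylsilyloxy)-2,3,4a,5,8,8a-hexahydrochromen-4-one, cis ring fusion, transient centres C4a, C5, C8, C8a undefined (not isolated) | COc1c(OCOC)ccc([C@@H]2CC(=O)C3(S(=O)c4ccccc4)C(O2)C(CC=C(C)C)C(O[Si](C)(C)C)=CC3(OC)O[Si](C)(C)C)c1CC=C(C)C | intermediate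
22 | (2S)-2-Ar-5-methoxy-8-prenyl-5,7-bis(trimethylsilyloxy)-2,3,5,8-tetrahydrochromen-4-one, C5 and C8 undefined (not isolated) | COc1c(OCOC)ccc([C@@H]2CC(=O)C3=C(O2)C(CC=C(C)C)C(O[Si](C)(C)C)=CC3(OC)O[Si](C)(C)C)c1CC=C(C)C | intermediate
23 | (2S)-5,7-dihydroxy-2-[3-methoxy-4-(methoxymethoxy)-2-(3-methylbut-2-enyl)phenyl]-8-(3-methylbut-2-enyl)chroman-4-one | COc1c(OCOC)ccc([C@@H]2CC(=O)c3c(O)cc(O)c(CC=C(C)C)c3O2)c1CC=C(C)C | intermediate
24 | (2S)-5,7-dihydroxy-2-[4-hydroxy-3-methoxy-2-(3-methylbut-2-enyl)phenyl]-8-(3-methylbut-2-enyl)chroman-4-one (CNP0282226.1) | COc1c(O)ccc([C@@H]2CC(=O)c3c(O)cc(O)c(CC=C(C)C)c3O2)c1CC=C(C)C | target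

Total step count: 12. Longest linear sequence: 9 (steps 1–7, 11 and 12). The diene branch (steps 8–10) has three steps.

Steps most likely to fail

Step 11 (the one new method). Three processes could defeat it:
- The β-alkoxy enone may react too slowly, so that the diene decomposes first.
- The reaction may stop after the first bond, a Michael-type addition without closure of C5–C4a.
- Silyl transfer from the ketene acetal to the sulfinyl oxygen may divert the sulfoxide into Pummerer-type chemistry.

The fallback replaces the pericyclic annulation by three ionic reactions of known type. It sets out from 11 and 20 and rejoins the route at 23, so steps 5–7 are no longer needed. Me3SiOTf in CH2Cl2 at −78 °C converts 11 into its 4-silyloxy oxocarbenium ion. The terminal carbon of 20 attacks this ion at C8a in a Mukaiyama–Michael addition, a reaction known for dihydropyranones and chromones, to give the bis(silyl enol ether) Michael adduct F1. Saegusa–Ito oxidation of the C4 silyl enol ether with Pd(OAc)2 in MeCN restores the C4a=C8a bond and, after aqueous work-up, should give the 6-substituted dihydropyranone keto ester F2. Brief treatment with KOH in MeOH at 0 °C then closes C4a–C5 in the Claisen mode by which 3,5,7-triketo esters give acylphloroglucinols. The competing aldol mode (C6 onto C4) is excluded while ring C is intact, because its three-atom O1–C2–C3 bridge cannot span meta positions of a benzene ring. The cost is exposure of the flavanone to base, so contact time must be short and the enantiomeric purity of 23 must be checked.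

Step 4 (key step). The ortho-prenyl group crowds the formyl group and the para-alkoxy group lowers its electrophilicity, so slow conversion or poor facial selectivity may result. The fallback keeps the same two bonds but changes the diene, the mode of activation and the mechanism. It sets out from 8 and rejoins at 11. Aldehyde 8 is combined with the much more reactive (E)-1-(dimethylamino)-3-(tert-butyldimethylsilyloxy)buta-1,3-diene in toluene at −60 °C. The catalyst is α,α,α',α'-tetra(1-naphthyl)-2,2-dimethyl-1,3-dioxolane-4,5-dimethanol, used as the antipode that exposes the Si face, and it acts by hydrogen bonding. A concerted, metal-free [4+2] cycloaddition should give the aminal cycloadduct F3. Acetyl chloride at −78 °C then expels the amino and silyl groups to give 11.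

Step 2. Aryllithium 4 may lose LiBr to an aryne or suffer bromine migration before copper is in place, and some attack at the tertiary terminus of 3 is possible. The fallback reverses the order of events so that no bromine stands next to the carbanion. It sets out from 2 and rejoins at 8, replacing steps 2 and 3. n-BuLi and then DMF convert 2 into 3-methoxy-4-(methoxymethoxy)benzaldehyde F4. Condensation with cyclohexylamine over MgSO4 gives the N-cyclohexyl imine F5. n-BuLi in THF at −78 to 0 °C deprotonates the position flanked by the imine and the methoxy group (cooperative directed ortho-metalation) to give the 2-lithio imine F6. CuBr·SMe2 and 3 then deliver the 2-prenyl imine F7, and aqueous citric acid hydrolyses it to 8.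

Further compounds
F1 | step 11 | methyl 4-[(6S)-6-Ar-4-(trimethylsilyloxy)-5,6-dihydro-2H-pyran-2-yl]-7-methyl-3-(trimethylsilyloxy)octa-2,6-dienoate, C8 and C8a undefined | COC(=O)C=C(O[Si](C)(C)C)C(CC=C(C)C)C1C=C(O[Si](C)(C)C)C[C@@H](c2ccc(OCOC)c(OC)c2CC=C(C)C)O1
F2 | step 11 | methyl 4-[(2S)-2-Ar-4-oxo-2,3-dihydro-4H-pyran-6-yl]-7-methyl-3-oxooct-6-enoate, C8 undefined | COC(=O)CC(=O)C(CC=C(C)C)C1=CC(=O)C[C@@H](c2ccc(OCOC)c(OC)c2CC=C(C)C)O1
F3 | step 4 | (6S)-6-Ar-4-(tert-butyldimethylsilyloxy)-N,N-dimethyl-5,6-dihydro-2H-pyran-2-amine, aminal carbon undefined | CN(C)C1C=C(O[Si](C)(C)C(C)(C)C)C[C@@H](c2ccc(OCOC)c(OC)c2CC=C(C)C)O1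
F4 | step 2 | 3-methoxy-4-(methoxymethoxy)benzaldehyde | COCOc1ccc(C=O)cc1OC
F5 | step 2 | (E)-N-cyclohexyl-1-[3-methoxy-4-(methoxymethoxy)phenyl]methanimine | COCOc1ccc(/C=N/C2CCCCC2)cc1OC
F6 | step 2 | {6-[(E)-(cyclohexylimino)methyl]-2-methoxy-3-(methoxymethoxy)phenyl}lithium | COCOc1ccc(/C=N/C2CCCCC2)c([Li])c1OC
F7 | step 2 | (E)-N-cyclohexyl-1-[3-methoxy-4-(methoxymethoxy)-2-(3-methylbut-2-enyl)phenyl]methanimine | COCOc1ccc(/C=N/C2CCCCC2)c(CC=C(C)C)c1OC
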